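(The readings come from a simulation for substances that don't exist; noise was put on by code.)

Time the solid first, then read the rest of the flask against that clock.

| flask | Z | L | remark | time |
|---|---|---|---|---|
| Wednesday's | 0.47 M | 1.2 M | run made earlier |  |
| Tuesday's | 0.47 M | 2.1 M | run made earlier |  |
| summer | 0.47 M | 0.940 M |  | 2.5 min |
| dawn | 0.47 M | 1.90 M |  | 2.5 min |

| run | time / s | Z / % | G / % |
|---|---|---|---|
| Wednesday's | 20.0 | 81 | 3 |
| Wednesday's | 40.0 | 64 | 9 |
| Wednesday's | 60.0 | 49 | 18 |
| Wednesday's | 80.0 | 39 | 25 |
| Wednesday's | 120 | 14 | 31 |
| Tuesday's | 10.0 | 91 | 3 |
| Tuesday's | 15.0 | 84 | 1 |
| Tuesday's | 30.0 | 71 | 6 |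
| Tuesday's | 60.0 | 45 | 23 |
| Tuesday's | 120 | 0 | 43 |

(standard deviation of a reading: 1.5 percentage points)

- solid, in amounts per volume of the solution: Z
- the earlier runs were read with a standard deviation of 1.5 percentage points
- at the start none of Z is in solution
- what has only dissolved of Z counts as not reacted
- apart from what has only dissolved, what has gone from Z into another species counts as reacted, even if it can come back

* part of the Z that has reacted (what has only dissolved counts as not reacted) at the end, summer
* part of the Z that has reacted (what has only dissolved counts as not reacted) at the end, dawn
* what raising the concentration of L from its lowest to its highest value here does to the part of the Z that has reacted (what has only dissolved counts as not reacted) (changes below 5 percentage points count as none) (it falls / it rises / no change)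

Z starts as a solid, and Z that has merely dissolved still counts as unreacted, so you need the solid's pace before anything else. In Tuesday's run the solid loses 55 percentage points of the charge in 60.0 s, which is a flow of 0.00431 M/s. Dividing the charge c_Z of 0.47 M by that flow gives 109 s, the emptying time: how long the solid lasts at its opening flow, as if it were a zero-order feed. Wednesday's run gives 118 s by the same division, with c_L at 1.2 M against 2.1 M, so in these readings the opening flow follows L weakly.

Now order the clocks, fastest first. The emptying time comes first, and it is shorter than the asked 150 s. The pace of G comes next: Tuesday's G gains 20 points between 60.0 s and 120 s, which is a whole charge per 300 s, longer than the asked time. So on the first rung of Tuesday's run the solid empties into the solution faster than G appears, and a stock builds that is neither solid nor G. On the second rung you expect little solid, and the question becomes how much of that stock is still merely dissolved Z.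

The flow does slow, though. Wednesday's solid still stands at 14% after 120 s, more than Tuesday's 0%, which suggests that dissolved Z stays higher with less L. My own reckoning stops there: it puts dawn above summer and gives no figures, since these readings do not split the stock.

The forecast does give figures, 47% for summer and 65% for dawn, answers the question on raising c_L with "it rises", and adds: “The split of the gap is poorly determined.”

The flasks give 69.8% for summer and 89.8% for dawn, and the answer on raising c_L is "it rises", by 20 points.

    Q + L ⇌ X (K = 3.00 /M, k = 0.0600 /M/s)
    X ⇌ G + J (K = 0.220 M, k = 0.0480 /s)
    Q + J ⇌ D, settled at all times (K = 0.500 /M)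
    Z ⇌ Q, rate k4*(cs4 - [Q]) while solid is left; crystals form when [Q] > cs4 (solubility = 0.180 M, k = 0.0300 /s)

Q is the dissolved Z. Tuesday's emptying time of 109 s, read at 2.1 M of L, falls inside dawn's 150 s, and at 2.50 min dawn holds Z 0% and Q 10.2%. Summer, with less L than Wednesday's run and its 118 s, still holds Z 5.48% and Q 24.7% at 2.50 min. Now take the neighbour flask, dawn with 0.19 M of Z. Reckoned at Tuesday's flow, that charge has an emptying time of 44.1 s, an estimate that stands 106 s inside the run. At 2.50 min the neighbour flask holds Z 0% and Q 6.23%, with 93.8% of its Z reacted.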